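**Retrosynthetic overview**
- The target comes from late 6-O-angeloylation (mixed-anhydride esterification) of a 6α,8α-diol whose C16 hydroxyl is silyl-protected.
- The side chain is joined at C12–C13 by an intermolecular Evans syn-aldol between the C12 aldehyde of a tetranorlabdane core and the boron dienolate of (S)-N-crotonyl-4-benzyloxazolidinone, which sets C13. The C12 hydroxyl is then removed (Barton–McCombie) and the imide reduced to the C16 alcohol.
- Ring B stereocentres are relayed from C6: 6α-OH-directed epoxidation then LiAlH4 gives 8α-OH; the 9β two-carbon arm comes from a Johnson–Claisen shift of a 7β-allylic alcohol, itself made by Weitz–Scheffer epoxidation and Wharton transposition.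
- Ring order: ring B is the carbocycle of 2,6-dimethylbenzoquinone. Ring A is closed onto it first, by a catalytic enantioselective Diels–Alder reaction with allylidenecyclopropane that fixes the cis ring fusion. The spirocyclopropane is hydrogenolysed later to the C4 gem-dimethyl group.

Assumption: the SMILES is read literally as (5R,6S,8R,9R,10S,13R), i.e. a cis-fused decalin with 5-H and 10-CH3 on the same face; labdane numbering is used for locants and β is the face of the C10 methyl group.

**Step 1**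
Reactants: 1 cyclopropyltriphenylphosphonium bromide; 2 acrolein
Product: 4 allylidenecyclopropane, via cyclopropylidenetriphenylphosphorane 3 (not isolated)
Conditions: NaH, (MeOCH2CH2)2O, 60 °C; then 2, 0 °C → rt; distil
Reagents that add atoms: none
Why: Wittig olefination of the aldehyde by the non-stabilised ylide gives a diene whose cyclopropylidene end is a reactive stand-in for a gem-dimethyl terminus; no stereocentre is formed.

**Step 2**
Reactants: 4 allylidenecyclopropane; 5 2,6-dimethyl-1,4-benzoquinone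
Product: 6 cis-fused adduct (4a'R,8a'S)-2',8a'-dimethyl-4a',8a'-dihydro-8'H-spiro[cyclopropane-1,5'-naphthalene]-1',4'-dione (labdane numbering: C6 and C9 ketones, C7=C8(CH3), C2=C3, spirocyclopropane at C4, 5β-H, 10β-CH3)
Conditions: (R)-3,3-diphenyl-1-(2-methylphenyl)tetrahydro-1H,3H-pyrrolo[1,2-c][1,3,2]oxazaborole (20 mol %), HN(SO2CF3)2 (20 mol %), CH2Cl2, −78 → −40 °C
Reagents that add atoms: none
Why: Lewis-acid-catalysed enantioselective Diels–Alder reaction in which the boron cation binds the unhindered carbonyl (future C6), so the CH2 terminus of the diene attacks the methyl-bearing β-carbon (C10) and the spiro carbon ends up next to C5–H; suprafacial addition fixes the cis fusion and the catalyst's aryl group blocks one face, which by analogy with acrylate and quinone dienophiles should give the (5R,10S) adduct.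

**Step 3**
Reactants: 6 cis-fused ene-dione adduct
Product: 7 6α-hydroxy enone (6S; ketone at C9, C7=C8)
Conditions: NaBH4, CeCl3·7H2O, MeOH, −78 °C
Reagents that add atoms: none
Why: Luche 1,2-reduction picks the less hindered C6 carbonyl (C9 is flanked by the quaternary C10 and C8–CH3), and hydride arrives on the convex β-face of the folded cis-bicycle, so the hydroxyl is 6α (trans to 5-H).

**Step 4**
Reactants: 7 6α-hydroxy enone
Product: 8 6α-(tert-butyldimethylsilyloxy) enone
Conditions: t-BuMe2SiOTf, 2,6-lutidine, CH2Cl2, −78 → 0 °C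
Reagents that add atoms: tert-butyldimethylsilyl triflate, CC(C)(C)[Si](C)(C)OS(=O)(=O)C(F)(F)F
Why: Silylation under non-enolising conditions protects the secondary alcohol and places a bulky group on the α-face next to C7; no stereocentre changes.

**Step 5**
Reactants: 8 6α-silyloxy enone
Product: 9 7β,8β-epoxy-6α-silyloxy 9-ketone
Conditions: 30% H2O2, NaOH (aq., cat.), MeOH, 0 °C
Reagents that add atoms: hydrogen peroxide, OO
Why: Weitz–Scheffer nucleophilic epoxidation of the enone: hydroperoxide adds to C7 on the convex β-face, anti to the 6α-silyloxy group, so the oxirane is 7β,8β.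

**Step 6**
Reactants: 9 7β,8β-epoxy ketone
Product: 12 7β-hydroxy-6α-silyloxy C8=C9 alkene, via epoxy hydrazone 10 (not isolated), via alkenyldiazene 11 (not isolated)
Conditions: N2H4·H2O, AcOH (cat.), MeOH, 0 °C → rt
Reagents that add atoms: none
Why: Wharton transposition: hydrazone formation, oxirane C8–O cleavage and loss of N2 move the alkene to C8=C9, remove the C9 oxygen and leave the C7–O bond untouched, so the new allylic alcohol is 7β.

**Step 7**
Reactants: 12 7β-allylic alcohol; 13 triethyl orthoacetate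
Product: 15 ethyl 2-(6α-silyloxy-7-en-9β-yl)acetate, via mixed ketene acetal 14 (not isolated)
Conditions: 13 (excess), EtCO2H (cat.), 140 °C, −EtOH
Reagents that add atoms: none
Why: Johnson–Claisen rearrangement: the suprafacial [3,3] shift transfers the 7β C–O bond to a new C9–C11 bond on the β-face (9β arm, 9α-H) next to the quaternary C10 and regenerates the C7=C8 alkene.

**Step 8**
Reactants: 15 silyl ether ester
Product: 16 6α-hydroxy ester (allylic alcohol, C7=C8)
Conditions: Bu4NF, THF, 0 °C → rt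
Reagents that add atoms: none
Why: Fluoride desilylation frees the allylic 6α-hydroxyl needed to direct the next oxidation; the ester, alkenes and cyclopropane are inert.

**Step 9**
Reactants: 16 6α-hydroxy ester
Product: 17 7α,8α-epoxy-6α-hydroxy ester
Conditions: VO(acac)2 (5 mol %), t-BuOOH, CH2Cl2, 0 °C → rt
Reagents that add atoms: tert-butyl hydroperoxide, CC(C)(C)OO
Why: Hydroxyl-directed (vanadium-catalysed) epoxidation delivers oxygen syn to the 6α-OH, fixing C8 as 8α-O/8β-CH3; the allylic trisubstituted alkene reacts far faster than the remote ring A alkene.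

**Step 10**
Reactants: 17 epoxy alcohol ester
Product: 18 6α,8α,12-triol (ring A still C2=C3 with the spirocyclopropane)
Conditions: LiAlH4, THF, 0 °C → reflux
Reagents that add atoms: none
Why: Hydride reduces the ester to the C12 alcohol and opens the trisubstituted epoxide by SN2 attack at the secondary C7 from the β-face (trans-diaxial opening), leaving the tertiary 8α-OH with its configuration intact.

**Step 11**
Reactants: 18 unsaturated spiro triol
Product: 19 5β-13,14,15,16-tetranorlabdane-6α,8α,12-triol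
Conditions: H2 (4 atm), PtO2, AcOH–EtOAc (1:1), rt
Reagents that add atoms: none
Why: Catalytic hydrogenation saturates C2=C3, and hydrogenolysis of the least hindered CH2–CH2 bond of the spirocyclopropane unveils the C4 gem-dimethyl group; ring B now has no reducible group and no stereocentre is touched.

**Step 12**
Reactants: 19 triol
Product: 20 6,8,12-tris(triethylsilyl) ether
Conditions: Et3SiOTf, 2,6-lutidine, CH2Cl2, −78 °C → rt
Reagents that add atoms: triethylsilyl triflate, CC[Si](CC)(CC)OS(=O)(=O)C(F)(F)F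
Why: Exhaustive silylation (the triflate also caps the tertiary 8-OH) masks the hydroxyls that would otherwise form a lactol with the C12 aldehyde.

**Step 13**
Reactants: 20 tris(triethylsilyl) ether
Product: 22 6α,8α-bis(triethylsilyloxy)-5β-13,14,15,16-tetranorlabdan-12-al, via alkoxydimethylsulfonium chloride 21 (not isolated)
Conditions: (COCl)2, DMSO, CH2Cl2, −78 → −30 °C; then Et3N, −78 °C → rt
Reagents that add atoms: none
Why: Under Swern conditions only the primary triethylsilyl ether is cleaved and oxidised in one pot (secondary and tertiary silyl ethers are inert), giving the aldehyde directly.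

**Step 14**
Reactants: 23 (S)-4-benzyloxazolidin-2-one; 24 (E)-but-2-enoyl chloride
Product: 26 (S)-4-benzyl-3-[(E)-but-2-enoyl]oxazolidin-2-one, via lithium oxazolidinide 25 (not isolated)
Conditions: n-BuLi, THF, −78 °C; then 24, −78 → 0 °C
Reagents that add atoms: none
Why: N-Acylation of the lithiated auxiliary gives the crotonyl imide that supplies C13–C16.

**Step 15**
Reactants: 22 C12 aldehyde; 26 crotonyl imide
Product: 29 syn-aldol adduct (2'S,3'R)-2'-ethenyl-3'-hydroxy imide, via dibutylboron dienolate 27 (not isolated), via boron aldolate 28 (not isolated)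
Conditions: 26, Bu2BOTf, Et3N, CH2Cl2, −78 → 0 °C; then 22, −78 → 0 °C; pH 7 buffer, MeOH, 30% H2O2
Reagents that add atoms: none
Why: Intermolecular Evans syn-aldol reaction: the Z boron dienolate reacts at its α-carbon through a Zimmerman–Traxler chair with the benzyl group blocking one face, forming the C12–C13 bond and setting C13 (vinyl-bearing) in the configuration that is 13R in the target; the C12 carbinol is removed later.

**Step 16**
Reactants: 29 aldol adduct
Product: 30 12,16-diol (C13 bearing CH=CH2 and CH2OH)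
Conditions: LiBH4, MeOH (1 equiv), THF, 0 °C
Reagents that add atoms: none
Why: Reductive cleavage of the N-acyl oxazolidinone gives the primary C16 alcohol without epimerising C13 or conjugating the vinyl group, and returns the auxiliary.

**Step 17**
Reactants: 30 12,16-diol
Product: 31 16-O-(tert-butyldiphenylsilyl) ether with free 12-OH
Conditions: t-BuPh2SiCl, imidazole, CH2Cl2, 0 °C → rt
Reagents that add atoms: tert-butyl(chloro)diphenylsilane, CC(C)(C)[Si](Cl)(c1ccccc1)c1ccccc1
Why: The bulky silyl chloride reacts selectively at the primary hydroxyl, leaving the secondary C12 alcohol as the only free OH.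

**Step 18**
Reactants: 31 C12 alcohol
Product: 32 12-O-(imidazol-1-ylthiocarbonyl) derivative
Conditions: 1,1'-thiocarbonyldiimidazole, 4-(dimethylamino)pyridine (cat.), PhMe, 80 °C
Reagents that add atoms: 1,1'-thiocarbonyldiimidazole, S=C(n1ccnc1)n1ccnc1
Why: Neutral thioacylation converts the secondary alcohol into a radical-cleavable thiocarbonyl ester without base-induced side reactions.

**Step 19**
Reactants: 32 thiocarbonyl derivative
Product: 33 12-deoxy compound (13R)-6α,8α-bis(triethylsilyloxy)-16-(tert-butyldiphenylsilyloxy)-5β-labd-14-ene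
Conditions: Bu3SnH (0.3 M), 2,2'-azobis(isobutyronitrile) (cat.), PhMe, 100 °C
Reagents that add atoms: none
Why: Barton–McCombie deoxygenation replaces the C12 oxygen by hydrogen; the high stannane concentration traps the C12 radical before any homoallyl rearrangement, and C13 is untouched.

**Step 20**
Reactants: 33 tris-silyl ether
Product: 34 6α,8α-diol with the 16-O-silyl group retained
Conditions: pyridinium p-toluenesulfonate, MeOH–CH2Cl2, rt → 40 °C
Reagents that add atoms: none
Why: Mild acid methanolysis removes the two labile triethylsilyl ethers while the primary tert-butyldiphenylsilyl ether survives.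

**Step 21**
Reactants: 34 6α,8α-diol; 35 angelic acid ((Z)-2-methylbut-2-enoic acid)
Product: 37 6-O-angelate, via mixed anhydride 36 (not isolated)
Conditions: 35, 2,4,6-Cl3C6H2COCl, Et3N, PhMe, rt; then 34, PhMe, 80 °C
Reagents that add atoms: none
Why: Yamaguchi-type mixed-anhydride esterification without a nucleophilic amine catalyst acylates the secondary 6α-OH (the tertiary 8-OH is unreactive) and avoids Z → E isomerisation to the tiglate.

**Step 22**
Reactants: 37 silyl-protected angelate
Product: 38 target CNP0177054.1, (1S,3R,4R,4aS,8aR)-3-hydroxy-4-[(3R)-3-(hydroxymethyl)pent-4-en-1-yl]-3,4a,8,8-tetramethyldecahydronaphthalen-1-yl (2Z)-2-methylbut-2-enoate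
Conditions: HF·pyridine, pyridine, THF, 0 °C → rt
Reagents that add atoms: none
Why: Buffered fluoride desilylation frees the primary C16 alcohol without acyl migration or isomerisation of the angelate.

**Compound list**
1 | cyclopropyltriphenylphosphonium bromide | [Br-].C1CC1[P+](c1ccccc1)(c1ccccc1)c1ccccc1 | starting material
2 | acrolein | C=CC=O | starting material
3 | cyclopropylidenetriphenylphosphorane | C1CC1=P(c1ccccc1)(c1ccccc1)c1ccccc1 | intermediate (not isolated)
4 | allylidenecyclopropane | C=CC=C1CC1 | intermediate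
5 | 2,6-dimethyl-1,4-benzoquinone | CC1=CC(=O)C=C(C)C1=O | starting material
6 | cis-fused Diels–Alder adduct (5β-H, 10β-CH3; 6,9-dione; C2=C3, C7=C8; C4 spirocyclopropane) | O=C1[C@@]2(C)CC=CC3(CC3)[C@H]2C(=O)C=C1C | intermediate
7 | 6α-hydroxy enone | O=C1[C@@]2(C)CC=CC3(CC3)[C@H]2[C@@H](O)C=C1C | intermediate
8 | 6α-(tert-butyldimethylsilyloxy) enone | O=C1[C@@]2(C)CC=CC3(CC3)[C@H]2[C@@H](O[Si](C)(C)C(C)(C)C)C=C1C | intermediate
9 | 7β,8β-epoxy-6α-silyloxy 9-ketone | O=C1[C@@]2(C)CC=CC3(CC3)[C@H]2[C@@H](O[Si](C)(C)C(C)(C)C)[C@@H]4O[C@]14C | intermediate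
10 | hydrazone of 9 | NN=C1[C@@]2(C)CC=CC3(CC3)[C@H]2[C@@H](O[Si](C)(C)C(C)(C)C)[C@@H]4O[C@]14C | intermediate (not isolated)
11 | C9 alkenyldiazene with 7β-OH | N=NC1[C@@]2(C)CC=CC3(CC3)[C@H]2[C@@H](O[Si](C)(C)C(C)(C)C)[C@H](O)C(C)=1 | intermediate (not isolated)
12 | 7β-hydroxy-6α-silyloxy C8=C9 alkene | C1[C@@]2(C)CC=CC3(CC3)[C@H]2[C@@H](O[Si](C)(C)C(C)(C)C)[C@H](O)C(C)=1 | intermediate
13 | triethyl orthoacetate | CC(OCC)(OCC)OCC | starting material
14 | mixed ketene acetal of 12 | C1[C@@]2(C)CC=CC3(CC3)[C@H]2[C@@H](O[Si](C)(C)C(C)(C)C)[C@H](OC(=C)OCC)C(C)=1 | intermediate (not isolated)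
15 | ethyl 9β-acetate, 6α-silyloxy, C7=C8 | CCOC(=O)C[C@@H]1[C@@]2(C)CC=CC3(CC3)[C@H]2[C@@H](O[Si](C)(C)C(C)(C)C)C=C1C | intermediate
16 | 6α-hydroxy ester | CCOC(=O)C[C@@H]1[C@@]2(C)CC=CC3(CC3)[C@H]2[C@@H](O)C=C1C | intermediate
17 | 7α,8α-epoxy-6α-hydroxy ester | CCOC(=O)C[C@@H]1[C@@]2(C)CC=CC3(CC3)[C@H]2[C@@H](O)[C@H]4O[C@@]14C | intermediate
18 | 6α,8α,12-triol (C2=C3, spirocyclopropane) | OCC[C@@H]1[C@@]2(C)CC=CC3(CC3)[C@H]2[C@@H](O)C[C@@]1(C)O | intermediate
19 | 5β-13,14,15,16-tetranorlabdane-6α,8α,12-triol | OCC[C@@H]1[C@@]2(C)CCCC(C)(C)[C@H]2[C@@H](O)C[C@@]1(C)O | intermediate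
20 | 6,8,12-tris(triethylsilyl) ether | CC[Si](CC)(CC)OCC[C@@H]1[C@@]2(C)CCCC(C)(C)[C@H]2[C@@H](O[Si](CC)(CC)CC)C[C@@]1(C)O[Si](CC)(CC)CC | intermediate
21 | C12 alkoxydimethylsulfonium chloride | C[S+](C)OCC[C@@H]1[C@@]2(C)CCCC(C)(C)[C@H]2[C@@H](O[Si](CC)(CC)CC)C[C@@]1(C)O[Si](CC)(CC)CC.[Cl-] | intermediate (not isolated)
22 | 6α,8α-bis(triethylsilyloxy) C12 aldehyde | O=CC[C@@H]1[C@@]2(C)CCCC(C)(C)[C@H]2[C@@H](O[Si](CC)(CC)CC)C[C@@]1(C)O[Si](CC)(CC)CC | intermediate
23 | (S)-4-benzyloxazolidin-2-one | O=C1N[C@@H](Cc2ccccc2)CO1 | starting material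
24 | (E)-but-2-enoyl chloride | C/C=C/C(Cl)=O | starting material
25 | lithium (S)-4-benzyl-2-oxooxazolidin-3-ide | [Li]N1[C@@H](Cc2ccccc2)COC1=O | intermediate (not isolated)
26 | (S)-4-benzyl-3-[(E)-but-2-enoyl]oxazolidin-2-one | C/C=C/C(=O)N1[C@@H](Cc2ccccc2)COC1=O | intermediate
27 | dibutylboron Z-dienolate of 26 | C=C/C=C(\OB(CCCC)CCCC)N1[C@@H](Cc2ccccc2)COC1=O | intermediate (not isolated)
28 | dibutylboron aldolate | C=C[C@H](C(=O)N3[C@@H](Cc4ccccc4)COC3=O)[C@H](OB(CCCC)CCCC)C[C@@H]1[C@@]2(C)CCCC(C)(C)[C@H]2[C@@H](O[Si](CC)(CC)CC)C[C@@]1(C)O[Si](CC)(CC)CC | intermediate (not isolated)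
29 | syn-aldol adduct (2'S,3'R) | C=C[C@H](C(=O)N3[C@@H](Cc4ccccc4)COC3=O)[C@H](O)C[C@@H]1[C@@]2(C)CCCC(C)(C)[C@H]2[C@@H](O[Si](CC)(CC)CC)C[C@@]1(C)O[Si](CC)(CC)CC | intermediate
30 | 12,16-diol | C=C[C@H](CO)[C@H](O)C[C@@H]1[C@@]2(C)CCCC(C)(C)[C@H]2[C@@H](O[Si](CC)(CC)CC)C[C@@]1(C)O[Si](CC)(CC)CC | intermediate
31 | 16-O-(tert-butyldiphenylsilyl) 12-alcohol | C=C[C@H](CO[Si](c3ccccc3)(c4ccccc4)C(C)(C)C)[C@H](O)C[C@@H]1[C@@]2(C)CCCC(C)(C)[C@H]2[C@@H](O[Si](CC)(CC)CC)C[C@@]1(C)O[Si](CC)(CC)CC | intermediate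
32 | 12-O-(imidazol-1-ylthiocarbonyl) derivative | C=C[C@H](CO[Si](c3ccccc3)(c4ccccc4)C(C)(C)C)[C@H](OC(=S)n5ccnc5)C[C@@H]1[C@@]2(C)CCCC(C)(C)[C@H]2[C@@H](O[Si](CC)(CC)CC)C[C@@]1(C)O[Si](CC)(CC)CC | intermediate
33 | 12-deoxy tris-silyl ether (13R) | C=C[C@H](CO[Si](c3ccccc3)(c4ccccc4)C(C)(C)C)CC[C@@H]1[C@@]2(C)CCCC(C)(C)[C@H]2[C@@H](O[Si](CC)(CC)CC)C[C@@]1(C)O[Si](CC)(CC)CC | intermediate
34 | 6α,8α-diol, 16-O-silyl | C=C[C@H](CO[Si](c3ccccc3)(c4ccccc4)C(C)(C)C)CC[C@@H]1[C@@]2(C)CCCC(C)(C)[C@H]2[C@@H](O)C[C@@]1(C)O | intermediate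
35 | angelic acid | C/C=C(/C)C(=O)O | starting material
36 | angelic 2,4,6-trichlorobenzoic mixed anhydride | C/C=C(/C)C(=O)OC(=O)c1c(Cl)cc(Cl)cc1Cl | intermediate (not isolated)
37 | 6-O-angelate, 16-O-silyl | C=C[C@H](CO[Si](c3ccccc3)(c4ccccc4)C(C)(C)C)CC[C@@H]1[C@@]2(C)CCCC(C)(C)[C@H]2[C@@H](OC(=O)/C(C)=C\C)C[C@@]1(C)O | intermediate
38 | CNP0177054.1 | C=C[C@H](CO)CC[C@@H]1[C@@]2(C)CCCC(C)(C)[C@H]2[C@@H](OC(=O)/C(C)=C\C)C[C@@]1(C)O | target

**Totals**
Total step count: 22. Longest linear sequence: 21 steps (steps 1–13, then 15–22); step 14 is a one-step side branch.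

**Three steps most likely to fail, with fallbacks**

Step 2 (enantioselective cycloaddition). The diene is acid-sensitive, and ee, regiochemistry and absolute sense all depend on one catalyst. The fallback sets out from 4 and 5 and comes back at 7. The cycloaddition is run with BF3·OEt2 (CH2Cl2, −40 °C), which gives the same cis-adduct as a racemate, i.e. 6 together with the (4a'S,8a'R)-adduct F1. Luche reduction as in step 3 then gives 7 together with the enantiomeric 6-alcohol F2. Esterification with (S)-2-methoxy-2-phenylacetic acid (dicyclohexylcarbodiimide, 4-(dimethylamino)pyridine cat., CH2Cl2) gives the (S)-O-methylmandelate of 7 F3 and the (S)-O-methylmandelate of the antipodal alcohol F4, which are separated by chromatography. K2CO3 in MeOH on F3 returns 7 as a single enantiomer; its absolute configuration is then confirmed by X-ray or the mandelate NMR model.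

Step 6 (Wharton transposition). Hydrazone formation at the doubly flanked C9 ketone may be slow and low-yielding. The fallback sets out from 9 and comes back at 12. NaBH4 (MeOH, 0 °C) reduces the ketone to the 7β,8β-epoxy-9-ol F5; either C9 epimer serves. NaH, CS2, then MeI (THF) gives the S-methyl xanthate F6. Bu3SnH with 2,2'-azobis(isobutyronitrile) in PhH at 80 °C generates the C9 radical, which opens the neighbouring oxirane at C8–O to the C8=C9 alkene; the resulting C7 alkoxyl radical is reduced to 12 with the 7β C–O bond retained.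

Step 7 (Johnson–Claisen next to a quaternary carbon). Elimination of the allylic alcohol can compete at 140 °C. The fallback sets out from 12 and comes back at 15. Ac2O, pyridine and 4-(dimethylamino)pyridine give the 7β-acetate F7. LiN(iPr)2 and Me3SiCl (THF, −78 °C) give the trimethylsilyl ketene acetal F8, which rearranges on warming to 60 °C (Ireland–Claisen, same suprafacial transfer to the 9β position) to the trimethylsilyl ester F9. Aqueous work-up gives the 9β-acetic acid F10, and EtI with K2CO3 in DMF gives 15.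

**Further compounds**
F1 | step 2 | enantiomer of adduct 6, (4a'S,8a'R) | O=C1[C@]2(C)CC=CC3(CC3)[C@@H]2C(=O)C=C1C
F2 | step 2 | enantiomer of alcohol 7 | O=C1[C@]2(C)CC=CC3(CC3)[C@@H]2[C@H](O)C=C1C
F3 | step 2 | (S)-O-methylmandelate of 7 | O=C1[C@@]2(C)CC=CC3(CC3)[C@H]2[C@@H](OC(=O)[C@@H](OC)c4ccccc4)C=C1C
F4 | step 2 | (S)-O-methylmandelate of F2 | O=C1[C@]2(C)CC=CC3(CC3)[C@@H]2[C@H](OC(=O)[C@@H](OC)c4ccccc4)C=C1C
F5 | step 6 | 7β,8β-epoxy-6α-silyloxy 9-ol (C9 epimers) | OC1[C@@]2(C)CC=CC3(CC3)[C@H]2[C@@H](O[Si](C)(C)C(C)(C)C)[C@@H]4O[C@]14C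
F6 | step 6 | S-methyl xanthate of F5 | CSC(=S)OC1[C@@]2(C)CC=CC3(CC3)[C@H]2[C@@H](O[Si](C)(C)C(C)(C)C)[C@@H]4O[C@]14C
F7 | step 7 | 7β-acetate of 12 | C1[C@@]2(C)CC=CC3(CC3)[C@H]2[C@@H](O[Si](C)(C)C(C)(C)C)[C@H](OC(C)=O)C(C)=1
F8 | step 7 | trimethylsilyl ketene acetal of F7 | C1[C@@]2(C)CC=CC3(CC3)[C@H]2[C@@H](O[Si](C)(C)C(C)(C)C)[C@H](OC(=C)O[Si](C)(C)C)C(C)=1
F9 | step 7 | trimethylsilyl ester of the 9β-acetic acid | C[Si](C)(C)OC(=O)C[C@@H]1[C@@]2(C)CC=CC3(CC3)[C@H]2[C@@H](O[Si](C)(C)C(C)(C)C)C=C1C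
F10 | step 7 | 9β-acetic acid, 6α-silyloxy, C7=C8 | OC(=O)C[C@@H]1[C@@]2(C)CC=CC3(CC3)[C@H]2[C@@H](O[Si](C)(C)C(C)(C)C)C=C1C
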